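**Assumption:** the target is taken exactly as the given SMILES, i.e. 2S in the chromene and 1R,3R in the cyclohexane (ring methyls trans). The sense of induction in step 9 is assigned from a working model; if it turns out reversed, the antipodal (R,R)-ligand is used with no other change.

## Retrosynthetic overview

1. Ring D (pyran) is formed last: the O1–C2 bond and the C2 stereocentre come from an enantioselective oxidative 6-endo cyclization of a 2-allyl-4,6-dimethoxyresorcinol. The arene is symmetric, so either phenol gives the same chromene.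
2. The aryl–CH2 bond comes from ortho C-allylation of 4,6-dimethoxyresorcinol (ring C, bought as the dibromide) with an E allylic alcohol.
3. The E-trisubstituted alkene comes from methylalumination/hydroxymethylation of a terminal alkyne; the exocyclic methylene comes from the ring ketone.
4. The alkyne and ring ketone come from Eschenmoser–Tanabe fragmentation of an epoxy-octalone. The second carbocycle (ring B) is temporary: it is used to equilibrate the CHMe centre to trans and is then cleaved.
5. Ring order: ring A is present in 2,6-dimethylcyclohexanone (quaternary centre set by asymmetric Michael addition); ring B is formed and cleaved; ring C is bought; ring D is closed last.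

## Route

Step 1
Reactants: 1 2,6-dimethylcyclohexanone (cis/trans mixture); 2 (S)-1-phenylethylamine; 3 methyl vinyl ketone
Product: 6 (2R,6S)-2,6-dimethyl-2-(3-oxobutyl)cyclohexan-1-one, via ketimine 4 (not isolated), via adduct imine 5 (not isolated)
Conditions: 2 (1.05 equiv), p-TsOH (cat.), toluene, Dean–Stark, reflux; concentrate; 3 (1.5 equiv), THF, 40 °C, 4 d; 20% aq AcOH, rt; 2 recovered by base extraction
Reagents that add atoms: water (O)
Why: Asymmetric Michael addition of a chiral ketimine through its secondary enamine (d'Angelo deracemizing alkylation), in which the aza-ene-like transition state alkylates the substituted α-carbon on the face away from the phenyl group and sets C2 as R (the sense known for 2-methylcyclohexanone with the S amine), while C6 is expected mainly S (acceptor anti to the pseudoaxial 6-methyl) and is deliberately re-set in step 2.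

Step 2
Reactants: 6 (2R,6S)-2,6-dimethyl-2-(3-oxobutyl)cyclohexan-1-one
Product: 9 (4aR,8R)-4a,8-dimethyl-4,4a,5,6,7,8-hexahydronaphthalen-2(3H)-one, via ketol 7 (not isolated), via 8-epi-octalone 8 (not isolated)
Conditions: NaOMe (0.3 equiv), MeOH, reflux, 16 h
Reagents that add atoms: none
Why: Intramolecular aldol condensation (second half of a Robinson annulation) under equilibrating conditions, in which C8 epimerizes through the extended dienolate to the isomer with the 8-methyl equatorial and trans to the angular methyl (locked axial on ring B by the trigonal ring-fusion carbon, as in the 6β-to-6α methyl preference of steroidal 4-en-3-ones), so the future CHMe centre becomes R whatever the C6 ratio from step 1.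

Step 3
Reactants: 9 (4aR,8R)-4a,8-dimethyl-4,4a,5,6,7,8-hexahydronaphthalen-2(3H)-one
Product: 10 (4aR,8R)-1,8a-epoxy-4a,8-dimethyloctahydronaphthalen-2(1H)-one
Conditions: 30% H2O2, NaOH (cat.), MeOH, 0 °C to rt
Reagents that add atoms: hydrogen peroxide (OO)
Why: Weitz–Scheffer nucleophilic epoxidation of the enone, which leaves both existing centres untouched and gives oxirane diastereomers that converge in step 4.

Step 4
Reactants: 10 (4aR,8R)-1,8a-epoxy-4a,8-dimethyloctahydronaphthalen-2(1H)-one
Product: 12 (2R,6R)-2-(but-3-yn-1-yl)-2,6-dimethylcyclohexan-1-one, via tosylhydrazone 11 (not isolated)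
Conditions: TsNHNH2 (1.1 equiv), AcOH–CH2Cl2 1:1, −20 °C to rt
Reagents that add atoms: none
Why: Eschenmoser–Tanabe fragmentation of the α,β-epoxy tosylhydrazone cleaves the C1–C8a bond to give the ring ketone and a terminal alkyne, with both stereocentres as spectators and cold, weakly acidic conditions that do not enolize the new ketone.

Step 5
Reactants: 12 (2R,6R)-2-(but-3-yn-1-yl)-2,6-dimethylcyclohexan-1-one
Product: 13 (1R,3R)-1-(but-3-yn-1-yl)-1,3-dimethyl-2-methylidenecyclohexane
Conditions: Zn, CH2Br2, TiCl4 (pre-formed reagent, 3 equiv), THF–CH2Cl2, 0 °C to rt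
Reagents that add atoms: dibromomethane (BrCBr)
Why: Takai–Lombardo methylenation, whose non-basic gem-dizinc/titanium reagent methylenates hindered enolizable ketones without epimerizing the α-centre and leaves the terminal alkyne alone.

Step 6
Reactants: 13 (1R,3R)-1-(but-3-yn-1-yl)-1,3-dimethyl-2-methylidenecyclohexane
Product: 16 (2E)-5-[(1R,3R)-1,3-dimethyl-2-methylidenecyclohexyl]-3-methylpent-2-en-1-ol, via alkenylalane 14 (not isolated), via lithium alanate 15 (not isolated)
Conditions: AlMe3 (2.5 equiv), Cp2ZrCl2 (0.25 equiv), CH2Cl2, 0 °C to rt; evaporate; n-BuLi (1.1 equiv), THF, −78 °C; (CH2O)n, −78 °C to rt; aq KNaC4H4O6 (potassium sodium tartrate)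
Reagents that add atoms: trimethylaluminium (C[Al](C)C); paraformaldehyde, reacting as formaldehyde (C=O)
Why: Negishi zirconium-catalysed methylalumination is a syn addition with methyl on the internal carbon, so the alkenylalane and, after ate-complex formation and trapping with formaldehyde with retention, the allylic alcohol are the E isomer only, while the hindered exocyclic alkene is inert.

Step 7
Reactants: 17 1,5-dibromo-2,4-dimethoxybenzene
Product: 18 4,6-dimethoxybenzene-1,3-diol
Conditions: Pd2(dba)3 (2 mol %), tBuXPhos (8 mol %), KOH (6 equiv), 1,4-dioxane–H2O 1:1, 100 °C, argon; then aq HCl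
Reagents that add atoms: potassium hydroxide ([K+].[OH-])
Why: Palladium-catalysed hydroxylation of aryl bromides with hydroxide (Buchwald-type C–O coupling), in which the bulky biarylphosphine drives C–O reductive elimination so that both bromides are exchanged; no stereocentre is involved.

Step 8
Reactants: 16 (2E)-5-[(1R,3R)-1,3-dimethyl-2-methylidenecyclohexyl]-3-methylpent-2-en-1-ol; 18 4,6-dimethoxybenzene-1,3-diol
Product: 19 2-[(2E)-5-[(1R,3R)-1,3-dimethyl-2-methylidenecyclohexyl]-3-methylpent-2-en-1-yl]-4,6-dimethoxybenzene-1,3-diol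
Conditions: 18 (2 equiv), acidic Al2O3 (2 g per mmol), 1,2-dichloroethane, 80 °C, N2
Reagents that add atoms: none
Why: Alumina-templated ortho C-allylation of a phenol with an allylic alcohol (Friedel–Crafts type), in which the surface-bound phenoxide directs the allyl cation equivalent to C2, the only position ortho to a hydroxyl, and attack at the primary allyl terminus keeps the E geometry.

Step 9
Reactants: 19 2-[(2E)-5-[(1R,3R)-1,3-dimethyl-2-methylidenecyclohexyl]-3-methylpent-2-en-1-yl]-4,6-dimethoxybenzene-1,3-diol
Product: 20 metachromin B: (2S)-2-{2-[(1R,3R)-1,3-dimethyl-2-methylidenecyclohexyl]ethyl}-6,8-dimethoxy-2-methyl-2H-chromen-5-ol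
Conditions: Pd(OCOCF3)2 (10 mol %), (S)-2,2'-bis[(4S)-4-isopropyl-4,5-dihydrooxazol-2-yl]-1,1'-binaphthyl (boxax ligand, 12 mol %), p-benzoquinone (2 equiv), MeOH, 40 °C, argon, dark
Reagents that add atoms: none
Why: Proposed new method: an enantioselective 6-endo Wacker-type oxidative cyclization in which the cationic divalent palladium phenoxide, held in the C2-symmetric pocket of the binaphthyl bis(oxazoline), binds one face of the E-trisubstituted alkene, the phenol oxygen adds to the more substituted (Markovnikov) alkene carbon to form the O1–C2 bond and the 2S quaternary centre, and palladium on C3 then undergoes β-hydride elimination with the only β-hydrogens available (benzylic C4) to give the 2H-chromene while benzoquinone reoxidizes the zerovalent palladium; either phenol gives the same product, the remote ring centres leave the step under catalyst control, and the closest known reaction types are the boxax–palladium asymmetric Wacker-type cyclization of o-allylphenols to 2,2-disubstituted dihydrobenzofurans (5-exo) and the non-asymmetric palladium-catalysed conversion of o-prenylphenols into 2H-chromenes.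

## Compound list

1 | 2,6-dimethylcyclohexanone (cis/trans mixture) | CC1CCCC(C)C1=O | starting material
2 | (S)-1-phenylethylamine | C[C@H](N)c1ccccc1 | starting material (recovered auxiliary)
3 | methyl vinyl ketone | CC(=O)C=C | starting material
4 | N-[(1S)-1-phenylethyl]-2,6-dimethylcyclohexan-1-imine (ring methyl centres unassigned; equilibrates with the secondary enamine) | CC1CCCC(C)C1=N[C@@H](C)c1ccccc1 | intermediate (not isolated)
5 | (2R,6S)-2,6-dimethyl-2-(3-oxobutyl)-N-[(1S)-1-phenylethyl]cyclohexan-1-imine | CC(=O)CC[C@@]1(C)CCC[C@H](C)C1=N[C@@H](C)c1ccccc1 | intermediate (not isolated)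
6 | (2R,6S)-2,6-dimethyl-2-(3-oxobutyl)cyclohexan-1-one (major C6 epimer) | CC(=O)CC[C@@]1(C)CCC[C@H](C)C1=O | intermediate
7 | (4aR,8S)-8a-hydroxy-4a,8-dimethyloctahydronaphthalen-2(1H)-one (8a centre undefined) | O=C1CC[C@@]2(C)CCC[C@H](C)C2(O)C1 | intermediate (not isolated)
8 | (4aR,8S)-4a,8-dimethyl-4,4a,5,6,7,8-hexahydronaphthalen-2(3H)-one | O=C1CC[C@@]2(C)CCC[C@H](C)C2=C1 | intermediate (not isolated)
9 | (4aR,8R)-4a,8-dimethyl-4,4a,5,6,7,8-hexahydronaphthalen-2(3H)-one | O=C1CC[C@@]2(C)CCC[C@@H](C)C2=C1 | intermediate
10 | (4aR,8R)-1,8a-epoxy-4a,8-dimethyloctahydronaphthalen-2(1H)-one (oxirane diastereomers) | O=C1CC[C@@]2(C)CCC[C@@H](C)C23OC13 | intermediate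
11 | 4-methylbenzenesulfonohydrazone of 10 | Cc1ccc(cc1)S(=O)(=O)NN=C1CC[C@@]2(C)CCC[C@@H](C)C23OC13 | intermediate (not isolated)
12 | (2R,6R)-2-(but-3-yn-1-yl)-2,6-dimethylcyclohexan-1-one | C#CCC[C@@]1(C)CCC[C@@H](C)C1=O | intermediate
13 | (1R,3R)-1-(but-3-yn-1-yl)-1,3-dimethyl-2-methylidenecyclohexane | C#CCC[C@@]1(C)CCC[C@@H](C)C1=C | intermediate
14 | [(1E)-4-[(1R,3R)-1,3-dimethyl-2-methylidenecyclohexyl]-2-methylbut-1-en-1-yl]dimethylalane | C[Al](C)/C=C(\C)CC[C@@]1(C)CCC[C@@H](C)C1=C | intermediate (not isolated)
15 | lithium butyl[(1E)-4-[(1R,3R)-1,3-dimethyl-2-methylidenecyclohexyl]-2-methylbut-1-en-1-yl]dimethylalanate | [Li+].CCCC[Al-](C)(C)/C=C(\C)CC[C@@]1(C)CCC[C@@H](C)C1=C | intermediate (not isolated)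
16 | (2E)-5-[(1R,3R)-1,3-dimethyl-2-methylidenecyclohexyl]-3-methylpent-2-en-1-ol | OC/C=C(\C)CC[C@@]1(C)CCC[C@@H](C)C1=C | intermediate
17 | 1,5-dibromo-2,4-dimethoxybenzene | COc1cc(OC)c(Br)cc1Br | starting material
18 | 4,6-dimethoxybenzene-1,3-diol | COc1cc(OC)c(O)cc1O | intermediate
19 | 2-[(2E)-5-[(1R,3R)-1,3-dimethyl-2-methylidenecyclohexyl]-3-methylpent-2-en-1-yl]-4,6-dimethoxybenzene-1,3-diol | COc1cc(OC)c(O)c(C/C=C(\C)CC[C@@]2(C)CCC[C@@H](C)C2=C)c1O | intermediate
20 | metachromin B, (2S)-2-{2-[(1R,3R)-1,3-dimethyl-2-methylidenecyclohexyl]ethyl}-6,8-dimethoxy-2-methyl-2H-chromen-5-ol | C=C1[C@H](C)CCC[C@]1(C)CC[C@@]1(C)C=Cc2c(O)c(OC)cc(OC)c2O1 | target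

## Step count and risk

Total step count: 9. Longest linear sequence: 8 (steps 1–6, 8, 9); step 7 is a one-step branch.

**Step 9 (the proposed new cyclization).** Likely failure modes are 5-exo closure to a 2-alkenyl-dihydrobenzofuran, low enantioselectivity, racemic background cyclization through quinone-mediated dehydrogenation, and migration of the exocyclic alkene by palladium hydride. The fallback uses known chemistry, sets out from 19 and comes back at 20. Reagent-controlled asymmetric selenoetherification with the chiral electrophile 2-(1-hydroxypropyl)benzeneselenenyl triflate (as the single enantiomer that gives the 2S,3R product; from the diselenide with Br2 then AgOSO2CF3; CH2Cl2–Et2O, −78 °C) closes the pyran ring 6-endo by anti addition, with Se on C3 and O on the tertiary carbon, to give the 3-selanylchroman F1. The minor C2/C3 diastereomer is removed by chromatography at this stage, and the sense of induction is to be established on the first run. Oxidation with H2O2/pyridine (0 °C to rt) gives the selenoxide F2, which undergoes syn elimination towards the only β-hydrogens (C4) to give 20.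

**Step 8 (C-allylation on alumina).** Likely failure modes are acid-induced chroman formation, migration of the exocyclic alkene, and E/Z erosion. The fallback sets out from 16 and 18 and comes back at 19. Alcohol 16 is converted with PBr3 (Et2O, 0 °C) into the allylic bromide F3. Diol 18 is protected (MOMCl, i-Pr2NEt, CH2Cl2) as the bis(methoxymethyl) ether F4, which is lithiated between the two acetal oxygens (n-BuLi, THF, 0 °C) to the aryllithium F5. F5 is alkylated with F3 (−78 to 0 °C) to the coupled bis(methoxymethyl) ether F6, and brief HCl/MeOH at rt removes both acetals to give 19.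

**Step 5 (methylenation of the hindered ketone beside a terminal alkyne).** Likely failure modes are incomplete conversion and loss of the C6 configuration if a basic reagent is needed. The fallback sets out from 12 and comes back at 13 by Peterson olefination. Me3SiCH2MgCl with CeCl3 (3 equiv, THF, −78 to 0 °C; a weakly basic organocerium that adds without enolizing C6) gives the β-hydroxysilane F7, and KH (THF, 0 °C) brings about syn elimination of silanolate to give 13.

## Further compounds

F1 | step 9 | (2S,3R)-2-{2-[(1R,3R)-1,3-dimethyl-2-methylidenecyclohexyl]ethyl}-3-{[2-(1-hydroxypropyl)phenyl]selanyl}-6,8-dimethoxy-2-methyl-3,4-dihydro-2H-chromen-5-ol (hydroxypropyl stereochemistry not shown here or in F2) | CCC(O)c1ccccc1[Se][C@@H]1Cc2c(O)c(OC)cc(OC)c2O[C@@]1(C)CC[C@@]3(C)CCC[C@@H](C)C3=C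
F2 | step 9 | Se-oxide of F1 (configuration at selenium undefined) | CCC(O)c1ccccc1[Se](=O)[C@@H]1Cc2c(O)c(OC)cc(OC)c2O[C@@]1(C)CC[C@@]3(C)CCC[C@@H](C)C3=C
F3 | step 8 | (1R,3R)-1-[(3E)-5-bromo-3-methylpent-3-en-1-yl]-1,3-dimethyl-2-methylidenecyclohexane | BrC/C=C(\C)CC[C@@]1(C)CCC[C@@H](C)C1=C
F4 | step 8 | 1,5-dimethoxy-2,4-bis(methoxymethoxy)benzene | COCOc1cc(OCOC)c(OC)cc1OC
F5 | step 8 | [3,5-dimethoxy-2,6-bis(methoxymethoxy)phenyl]lithium | [Li]c1c(OCOC)c(OC)cc(OC)c1OCOC
F6 | step 8 | bis(methoxymethyl) ether of 19 | COCOc1c(C/C=C(\C)CC[C@@]2(C)CCC[C@@H](C)C2=C)c(OCOC)c(OC)cc1OC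
F7 | step 5 | (2R,6R)-2-(but-3-yn-1-yl)-2,6-dimethyl-1-[(trimethylsilyl)methyl]cyclohexan-1-ol (C1 epimers) | C#CCC[C@@]1(C)CCC[C@@H](C)C1(O)C[Si](C)(C)C
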